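**Retrosynthetic overview** (chain numbered C1 = CH2OBz … C16, C20 = lactone C=O)
1. Target 22 ⇐ acetylation of hydroxy lactone 21. Lactone ring A, the only ring made in the route, is closed second to last by Pd-catalysed cyclocarbonylation of alkynediol 20 (CO becomes C20; syn addition gives 10E).
2. 20 ⇐ C8 alcohol 18 by acetylation and acetonide removal (the dioxolane is a protecting ring carried in from the chiral pool).
3. 18 ⇐ three-component conjunctive coupling of alkenyl boronate 7, vinyllithium and bromoalkyne 13. A Pd-induced 1,2-shift of the alkenyl group from boron to carbon makes C7–C8 and sets C8 (R); C9–C10 closes in the same catalytic cycle.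
4. 7 ⇐ prenol + 1-bromobut-2-yne (2Z alkene by directed dianion alkylation), benzaldehyde (benzoate), Cu-catalysed syn protoboration (future 6E geometry).
5. 13 ⇐ acetonide of D-erythronolactone (C12 and C13 from the chiral pool): lactone to alkyne, CH2OH to isobutenyl, alkyne bromination.

Assumption: 8 is bought as the acetonide-protected form of D-erythronolactone (C4H6O4) and the acetonide is kept as the diol protecting group until step 10.

**Step 1**
Reactants: 1 3-methylbut-2-en-1-ol (prenol); 2 1-bromobut-2-yne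
Product: 4 (2Z)-3-methyloct-2-en-6-yn-1-ol, via prenol dianion 3 (not isolated)
Conditions: n-BuLi (2.1 equiv), TMEDA (2.1 equiv), Et2O, 0 °C → rt, 20 h; then 2 (0.9 equiv), THF, −78 → 0 °C; H2O
Reagents that add atoms: none
Why: Hydroxyl-directed allylic dimetalation of prenol removes a proton from the methyl cis to CH2OLi, and SN2 alkylation of the chelated Z-allyl dianion at its terminal carbon fixes the 2Z alkene (C4 cis to C1); the 2-alkylated isomer is the expected minor by-product and is removed by chromatography.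

**Step 2**
Reactants: 4 (2Z)-3-methyloct-2-en-6-yn-1-ol; 5 benzaldehyde
Product: 6 (2Z)-3-methyloct-2-en-6-yn-1-yl benzoate
Conditions: 5 (1.3 equiv), 1,3-dimethyl-1,2,4-triazolium iodide (5 mol %), DBU (1.1 equiv), 3,3′,5,5′-tetra-tert-butyldiphenoquinone (1.3 equiv), THF, rt
Reagents that add atoms: none
Why: NHC-catalysed oxidative esterification, in which the Breslow intermediate of benzaldehyde is oxidised by the quinone to an acyl azolium that acylates the primary allylic alcohol without touching the alkyne or the Z alkene.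

**Step 3**
Reactants: 6 (2Z)-3-methyloct-2-en-6-yn-1-yl benzoate
Product: 7 (2Z,6Z)-3-methyl-7-(4,4,5,5-tetramethyl-1,3,2-dioxaborolan-2-yl)octa-2,6-dien-1-yl benzoate
Conditions: B2pin2 (1.1 equiv), (IPr)CuCl (5 mol %; IPr = 1,3-bis(2,6-diisopropylphenyl)imidazol-2-ylidene), NaOtBu (6 mol %), MeOH (2 equiv), THF, rt
Reagents that add atoms: bis(pinacolato)diboron, CC1(C)OB(OC1(C)C)B1OC(C)(C)C(C)(C)O1
Why: Cu-catalysed protoboration (syn borylcupration, then protonation of the alkenylcopper by MeOH) puts boron on the less hindered methyl-bearing alkyne carbon (about 6–9:1 expected) and H and B on the same side, so boron is trans to the C5 chain, which becomes 6E once carbon replaces boron.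

**Step 4**
Reactants: 8 2,3-O-isopropylidene-D-erythronolactone
Product: 10 [(4R,5S)-5-ethynyl-2,2-dimethyl-1,3-dioxolan-4-yl]methanol, via lactol 9 (not isolated)
Conditions: i-Bu2AlH (1.1 equiv), CH2Cl2, −78 °C; then MeOH, K2CO3 (2.5 equiv), dimethyl (1-diazo-2-oxopropyl)phosphonate (1.4 equiv), 0 °C → rt
Reagents that add atoms: dimethyl (1-diazo-2-oxopropyl)phosphonate (Bestmann–Ohira reagent), COP(=O)(OC)C(=[N+]=[N-])C(C)=O
Why: Hydride reduction stops at the lactol, whose open hydroxy-aldehyde form undergoes Seyferth–Gilbert homologation (Bestmann–Ohira variant) to the terminal alkyne; both stereocentres (future C12 and C13) come unchanged from D-erythronolactone.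

**Step 5**
Reactants: 10 [(4R,5S)-5-ethynyl-2,2-dimethyl-1,3-dioxolan-4-yl]methanol
Product: 11 (4S,5S)-5-ethynyl-2,2-dimethyl-1,3-dioxolane-4-carbaldehyde
Conditions: Dess–Martin periodinane (1.3 equiv), pyridine, CH2Cl2, 0 °C → rt; used crude
Reagents that add atoms: none
Why: Dess–Martin oxidation gives the aldehyde under non-epimerising conditions, so the cis-dioxolane α-alkoxy centre is kept.

**Step 6**
Reactants: 11 (4S,5S)-5-ethynyl-2,2-dimethyl-1,3-dioxolane-4-carbaldehyde
Product: 12 (4S,5R)-4-ethynyl-2,2-dimethyl-5-(2-methylprop-1-en-1-yl)-1,3-dioxolane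
Conditions: i-PrPPh3I (1.3 equiv), n-BuLi (1.25 equiv), THF, 0 °C; then 11, −78 → 0 °C
Reagents that add atoms: isopropyltriphenylphosphonium iodide, CC(C)[P+](c1ccccc1)(c1ccccc1)c1ccccc1.[I-]
Why: Wittig olefination with the non-stabilised isopropylidene ylide is fast at low temperature, so the α-centre is not epimerised; the ylide is too weak a base to deprotonate the alkyne and the gem-dimethyl alkene has no geometry to control.

**Step 7**
Reactants: 12 (4S,5R)-4-ethynyl-2,2-dimethyl-5-(2-methylprop-1-en-1-yl)-1,3-dioxolane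
Product: 13 (4S,5R)-4-(bromoethynyl)-2,2-dimethyl-5-(2-methylprop-1-en-1-yl)-1,3-dioxolane
Conditions: NBS (1.1 equiv), AgNO3 (10 mol %), acetone, rt, dark
Reagents that add atoms: N-bromosuccinimide, BrN1C(=O)CCC1=O
Why: Silver-catalysed electrophilic bromination of the terminal alkyne proceeds through the silver acetylide and is much faster than any reaction of NBS with the trisubstituted alkene in dry acetone.

**Step 8**
Reactants: 7 (2Z,6Z)-3-methyl-7-(4,4,5,5-tetramethyl-1,3,2-dioxaborolan-2-yl)octa-2,6-dien-1-yl benzoate; 14 bromoethene (vinyl bromide); 13 (4S,5R)-4-(bromoethynyl)-2,2-dimethyl-5-(2-methylprop-1-en-1-yl)-1,3-dioxolane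
Product: 18 (2Z,6E,8R)-11-[(4S,5R)-2,2-dimethyl-5-(2-methylprop-1-en-1-yl)-1,3-dioxolan-4-yl]-8-hydroxy-3,7-dimethylundeca-2,6-dien-10-yn-1-yl benzoate, via vinyllithium 15 (not isolated), via lithium borate 16 (not isolated), via boronic ester 17 (not isolated)
Conditions: 14 (1.0 equiv), t-BuLi (2.0 equiv), Et2O, −78 °C; add to 7 (1.0 equiv) in THF, −78 → 0 °C; then 13 (1.1 equiv), Pd(OAc)2 (2 mol %), (Sp,Sp)-MandyPhos (C52H50FeN2P2, 2.4 mol %), NaOTf (3 equiv), THF, 45 °C; then NaBO3·4H2O, THF/H2O, rt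
Reagents that add atoms: sodium perborate tetrahydrate (NaBO3·4H2O), [Na+].[O-]B1OO1.O.O.O.O
Why: Proposed new method: a Pd/MandyPhos-catalysed enantioselective conjunctive cross-coupling that uses a 1-bromoalkyne as electrophile and a functionalised trisubstituted 1-methylalkenyl group as migrating group; vinyllithium adds to boron of 7 at −78 °C (far faster than to the benzoate) to give the bis(alkenyl) ate complex 16, zerovalent palladium inserts into the C(sp)–Br bond of 13, NaOTf strips bromide so that the cationic divalent alkynylpalladium binds the unsubstituted vinyl group of 16 on the face chosen by the ligand, the alkenyl group then shifts from boron to the adjacent carbon anti to palladium (1,2-metallate shift, forming C7–C8 and the C8 stereocentre with the alkene geometry retained), C(sp3)–C(sp) reductive elimination forms C9–C10, and perborate replaces boron by OH with retention to give 8R; the closest known reaction is the Pd/MandyPhos conjunctive cross-coupling of vinyl and bis(alkenyl) boron ate complexes with aryl and alkenyl triflates or halides, the sense of induction is assigned by analogy with that series, is checked on 18 by Mosher ester analysis, and the (Rp,Rp) ligand is used if it proves opposite.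

**Step 9**
Reactants: 18 (2Z,6E,8R)-11-[(4S,5R)-2,2-dimethyl-5-(2-methylprop-1-en-1-yl)-1,3-dioxolan-4-yl]-8-hydroxy-3,7-dimethylundeca-2,6-dien-10-yn-1-yl benzoate
Product: 19 (2Z,6E,8R)-8-acetoxy-11-[(4S,5R)-2,2-dimethyl-5-(2-methylprop-1-en-1-yl)-1,3-dioxolan-4-yl]-3,7-dimethylundeca-2,6-dien-10-yn-1-yl benzoate
Conditions: Ac2O (1.5 equiv), Et3N, DMAP (5 mol %), CH2Cl2, 0 °C
Reagents that add atoms: acetic anhydride, CC(=O)OC(C)=O
Why: Standard acylation of the secondary allylic alcohol installs the C8 acetate and blocks this homopropargylic hydroxyl, so that only O13 can act as the nucleophile in step 11.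

**Step 10**
Reactants: 19 (2Z,6E,8R)-8-acetoxy-11-[(4S,5R)-2,2-dimethyl-5-(2-methylprop-1-en-1-yl)-1,3-dioxolan-4-yl]-3,7-dimethylundeca-2,6-dien-10-yn-1-yl benzoate
Product: 20 (2Z,6E,8R,12S,13R)-8-acetoxy-12,13-dihydroxy-3,7,15-trimethylhexadeca-2,6,14-trien-10-yn-1-yl benzoate
Conditions: AcOH/H2O/THF (3:1:1), 40 °C
Reagents that add atoms: none
Why: Mild acid-catalysed acetal hydrolysis frees the anti diol without cleaving the acetate or benzoate and without breaking a C–O bond at either stereocentre.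

**Step 11**
Reactants: 20 (2Z,6E,8R,12S,13R)-8-acetoxy-12,13-dihydroxy-3,7,15-trimethylhexadeca-2,6,14-trien-10-yn-1-yl benzoate
Product: 21 (2Z,6E,8R,10E)-8-acetoxy-10-[(4S,5R)-4-hydroxy-5-(2-methylprop-1-en-1-yl)-2-oxooxolan-3-ylidene]-3,7-dimethyldeca-2,6-dien-1-yl benzoate
Conditions: CO (7 atm), PdCl2 (5 mol %), SnCl2 (5 mol %), PPh3 (10 mol %), MeCN, 75 °C
Reagents that add atoms: carbon monoxide, [C-]#[O+]
Why: Pd-catalysed cyclocarbonylation of a homopropargylic alcohol: the alkoxycarbonyl–palladium species formed from O13 and CO adds syn across the alkyne in the exo mode (five-membered ring A, favoured over the four-membered ring from O12) and protonolysis of the alkenyl–Pd bond leaves H cis to the carbonyl, i.e. 10E; C12 and C13 are untouched, so the anti diol gives the trans 4,5-disubstituted lactone.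

**Step 12**
Reactants: 21 (2Z,6E,8R,10E)-8-acetoxy-10-[(4S,5R)-4-hydroxy-5-(2-methylprop-1-en-1-yl)-2-oxooxolan-3-ylidene]-3,7-dimethyldeca-2,6-dien-1-yl benzoate
Product: 22 (2Z,6E,8R,10E)-8-acetoxy-10-[(4S,5R)-4-acetoxy-5-(2-methylprop-1-en-1-yl)-2-oxooxolan-3-ylidene]-3,7-dimethyldeca-2,6-dien-1-yl benzoate (CNP0262857.1)
Conditions: Ac2O (1.5 equiv), pyridine, CH2Cl2, 0 °C → rt
Reagents that add atoms: acetic anhydride, CC(=O)OC(C)=O
Why: Acetylation of the remaining secondary allylic alcohol with Ac2O/pyridine, without DMAP, avoids SN2′ displacement of the Baylis–Hillman-type acetate.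

**Compound list**
1 | 3-methylbut-2-en-1-ol (prenol) | CC(C)=CCO | starting material
2 | 1-bromobut-2-yne | CC#CCBr | starting material
3 | lithium (2Z)-4-lithio-3-methylbut-2-en-1-olate (prenol dianion) | [Li]C/C(C)=C\CO[Li] | intermediate (not isolated)
4 | (2Z)-3-methyloct-2-en-6-yn-1-ol | CC#CCC/C(C)=C\CO | intermediate
5 | benzaldehyde | O=Cc1ccccc1 | starting material
6 | (2Z)-3-methyloct-2-en-6-yn-1-yl benzoate | CC#CCC/C(C)=C\COC(=O)c1ccccc1 | intermediate
7 | (2Z,6Z)-3-methyl-7-(4,4,5,5-tetramethyl-1,3,2-dioxaborolan-2-yl)octa-2,6-dien-1-yl benzoate (boron trans to the C5 chain) | CC1(C)OB(OC1(C)C)/C(C)=C/CC/C(C)=C\COC(=O)c1ccccc1 | intermediate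
8 | (3aR,6aR)-2,2-dimethyldihydrofuro[3,4-d][1,3]dioxol-4(3aH)-one (2,3-O-isopropylidene-D-erythronolactone) | CC1(C)O[C@@H]2COC(=O)[C@@H]2O1 | starting material
9 | 2,3-O-isopropylidene-D-erythrofuranose (lactol, anomer mixture) | CC1(C)O[C@@H]2COC(O)[C@@H]2O1 | intermediate (not isolated)
10 | [(4R,5S)-5-ethynyl-2,2-dimethyl-1,3-dioxolan-4-yl]methanol | C#C[C@@H]1OC(C)(C)O[C@@H]1CO | intermediate
11 | (4S,5S)-5-ethynyl-2,2-dimethyl-1,3-dioxolane-4-carbaldehyde | C#C[C@@H]1OC(C)(C)O[C@@H]1C=O | intermediate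
12 | (4S,5R)-4-ethynyl-2,2-dimethyl-5-(2-methylprop-1-en-1-yl)-1,3-dioxolane | C#C[C@@H]1OC(C)(C)O[C@@H]1C=C(C)C | intermediate
13 | (4S,5R)-4-(bromoethynyl)-2,2-dimethyl-5-(2-methylprop-1-en-1-yl)-1,3-dioxolane | BrC#C[C@@H]1OC(C)(C)O[C@@H]1C=C(C)C | intermediate
14 | bromoethene (vinyl bromide) | C=CBr | starting material
15 | vinyllithium | [Li]C=C | intermediate (not isolated)
16 | lithium ethenyl[(2Z,6Z)-8-(benzoyloxy)-6-methylocta-2,6-dien-2-yl](pinacolato)borate (ate complex of 7) | [Li+].C=C[B-]1(OC(C)(C)C(C)(C)O1)/C(C)=C/CC/C(C)=C\COC(=O)c1ccccc1 | intermediate (not isolated)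
17 | (2Z,6E,8R)-11-[(4S,5R)-2,2-dimethyl-5-(2-methylprop-1-en-1-yl)-1,3-dioxolan-4-yl]-3,7-dimethyl-8-(4,4,5,5-tetramethyl-1,3,2-dioxaborolan-2-yl)undeca-2,6-dien-10-yn-1-yl benzoate | CC1(C)OB(OC1(C)C)[C@H](CC#C[C@@H]2OC(C)(C)O[C@@H]2C=C(C)C)/C(C)=C/CC/C(C)=C\COC(=O)c1ccccc1 | intermediate (not isolated)
18 | (2Z,6E,8R)-11-[(4S,5R)-2,2-dimethyl-5-(2-methylprop-1-en-1-yl)-1,3-dioxolan-4-yl]-8-hydroxy-3,7-dimethylundeca-2,6-dien-10-yn-1-yl benzoate | O[C@H](CC#C[C@@H]1OC(C)(C)O[C@@H]1C=C(C)C)/C(C)=C/CC/C(C)=C\COC(=O)c1ccccc1 | intermediate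
19 | (2Z,6E,8R)-8-acetoxy-11-[(4S,5R)-2,2-dimethyl-5-(2-methylprop-1-en-1-yl)-1,3-dioxolan-4-yl]-3,7-dimethylundeca-2,6-dien-10-yn-1-yl benzoate | CC(=O)O[C@H](CC#C[C@@H]1OC(C)(C)O[C@@H]1C=C(C)C)/C(C)=C/CC/C(C)=C\COC(=O)c1ccccc1 | intermediate
20 | (2Z,6E,8R,12S,13R)-8-acetoxy-12,13-dihydroxy-3,7,15-trimethylhexadeca-2,6,14-trien-10-yn-1-yl benzoate | CC(=O)O[C@H](CC#C[C@H](O)[C@H](O)C=C(C)C)/C(C)=C/CC/C(C)=C\COC(=O)c1ccccc1 | intermediate
21 | (2Z,6E,8R,10E)-8-acetoxy-10-[(4S,5R)-4-hydroxy-5-(2-methylprop-1-en-1-yl)-2-oxooxolan-3-ylidene]-3,7-dimethyldeca-2,6-dien-1-yl benzoate | CC(=O)O[C@H](C/C=C1/C(=O)O[C@H](C=C(C)C)[C@H]1O)/C(C)=C/CC/C(C)=C\COC(=O)c1ccccc1 | intermediate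
22 | (2Z,6E,8R,10E)-8-acetoxy-10-[(4S,5R)-4-acetoxy-5-(2-methylprop-1-en-1-yl)-2-oxooxolan-3-ylidene]-3,7-dimethyldeca-2,6-dien-1-yl benzoate (CNP0262857.1) | CC(=O)O[C@H](C/C=C1/C(=O)O[C@H](C=C(C)C)[C@H]1OC(C)=O)/C(C)=C/CC/C(C)=C\COC(=O)c1ccccc1 | target

**Totals**
Total steps: 12. Longest linear sequence: 9 steps (8 → 22, steps 4–12); the other branch (1 → 22) is 8 steps.

**Three steps most likely to fail**

1. Step 8 (the proposed conjunctive coupling). Main dangers are direct alkenyl–alkynyl coupling without the 1,2-shift, bromine transfer from 13 to the ate complex, attack of vinyllithium on the benzoate, and an unknown level and sense of induction with an alkynyl electrophile. The fallback uses only known chemistry, sets out from 12 and 7 and comes back at 18. Alkyne 12 is deprotonated (n-BuLi, THF, −78 °C) and opened onto oxirane with BF3·OEt2 to give 4-[(4S,5R)-2,2-dimethyl-5-(2-methylprop-1-en-1-yl)-1,3-dioxolan-4-yl]but-3-yn-1-ol F1. Dess–Martin oxidation gives 4-[(4S,5R)-2,2-dimethyl-5-(2-methylprop-1-en-1-yl)-1,3-dioxolan-4-yl]but-3-ynal F2, which is used at once because it isomerises easily to the allenal. Boronate 7 is converted with retention of geometry (NaOMe, then ICl, THF/MeOH, −78 °C) into (2Z,6E)-7-iodo-3-methylocta-2,6-dien-1-yl benzoate F3. An asymmetric Nozaki–Hiyama–Kishi alkenylation of F2 with F3 (CrCl2, NiCl2 (cat.), chiral sulfonamide ligand, Et3N, THF, rt) then gives 18; this reaction tolerates the ester, alkyne and acetal.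

2. Step 3 (regioselectivity of boron delivery to a methyl/primary-alkyl alkyne; the regioisomeric boronate is hard to separate). The fallback sets out from 6 and comes back at 7. Stoichiometric hydrozirconation with Cp2Zr(H)Cl (1.5 equiv, THF, rt) is left to equilibrate, which places zirconium on the methyl-bearing carbon (about 9:1) and gives chlorobis(cyclopentadienyl)[(2E,6Z)-8-(benzoyloxy)-6-methylocta-2,6-dien-2-yl]zirconium F4. Zr-to-B transmetalation with B-chlorocatecholborane (CH2Cl2, 0 °C) gives (2Z,6Z)-7-(1,3,2-benzodioxaborol-2-yl)-3-methylocta-2,6-dien-1-yl benzoate F5, and ligand exchange with pinacol gives 7.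

3. Step 11 (cyclocarbonylation of a free diol in the presence of two allylic esters; possible competition from O12 or slow insertion of the internal alkyne). The fallback sets out from 20 and comes back at 21. Hydroxyl-directed, PdCl2(PPh3)2-catalysed syn hydrostannation (Bu3SnH, THF, 0 °C) puts tin on C11, next to the propargylic carbinol, giving the (10E)-11-(tributylstannyl) alkene of 20 F6 (other centres as in 20). Iododestannylation (I2, CH2Cl2, 0 °C) with retention gives the (10E)-11-iodo alkene F7. Carbonylative lactonisation (Pd(PPh3)4 (5 mol %), CO (1 atm), K2CO3, MeCN, 50 °C) closes ring A through O13 with retention, which gives the same 10E lactone 21.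

**Further compounds**
F1 | step 8 | 4-[(4S,5R)-2,2-dimethyl-5-(2-methylprop-1-en-1-yl)-1,3-dioxolan-4-yl]but-3-yn-1-ol | OCCC#C[C@@H]1OC(C)(C)O[C@@H]1C=C(C)C
F2 | step 8 | 4-[(4S,5R)-2,2-dimethyl-5-(2-methylprop-1-en-1-yl)-1,3-dioxolan-4-yl]but-3-ynal | O=CCC#C[C@@H]1OC(C)(C)O[C@@H]1C=C(C)C
F3 | step 8 | (2Z,6E)-7-iodo-3-methylocta-2,6-dien-1-yl benzoate | C/C(I)=C\CC/C(C)=C\COC(=O)c1ccccc1
F4 | step 3 | chlorobis(cyclopentadienyl)[(2E,6Z)-8-(benzoyloxy)-6-methylocta-2,6-dien-2-yl]zirconium | C/C(=C\CC/C(C)=C\COC(=O)c1ccccc1)[Zr](Cl)(C1C=CC=C1)C1C=CC=C1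
F5 | step 3 | (2Z,6Z)-7-(1,3,2-benzodioxaborol-2-yl)-3-methylocta-2,6-dien-1-yl benzoate | C/C(=C\CC/C(C)=C\COC(=O)c1ccccc1)B1Oc2ccccc2O1
F6 | step 11 | (10E)-11-(tributylstannyl) alkene from syn hydrostannation of 20 | CC(=O)O[C@H](C/C=C(/[Sn](CCCC)(CCCC)CCCC)[C@H](O)[C@H](O)C=C(C)C)/C(C)=C/CC/C(C)=C\COC(=O)c1ccccc1
F7 | step 11 | (10E)-11-iodo alkene from F6 | CC(=O)O[C@H](C/C=C(/I)[C@H](O)[C@H](O)C=C(C)C)/C(C)=C/CC/C(C)=C\COC(=O)c1ccccc1
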